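**Retrosynthetic overview**

1. The target (upper unit 2S,3R,4S; lower unit 2R,3R,4R) is traced back to its hexabenzyl ether, whose upper C3–OH and C4–H come from hydroboration of a 4-aryl-flav-3-ene on the face opposite the 2-aryl group.
2. That alkene comes from a 4-aryl-flavan-3-one. Its interflavan C4–C6 bond is cut between the α-carbon of a flavan-3-one and the C6–H of the complete lower unit. Both centres are nucleophilic by nature, so the ketone is used as its enolonium (α-cation) equivalent.
3. The lower unit is an all-cis 3,4-carbonate, made from a 2,3-cis-flavan-3-ol Boc carbonate by C4–H oxidation with internal oxygen delivery. Both units go back to enantiomeric flavan-3-ones.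
4. The flavan-3-ones come from enantiomeric 2-aryl-2H-chromenes, both made from one chromene acetal (from daphnetin) and one batch of diethyl arylboronate by catalytic asymmetric boronate addition.
5. Ring order: rings A and the pyran rings C are bought with the coumarin, rings B enter with the boronate, and no ring is closed late. Ring C is only re-functionalised (C2 aryl, C3 oxygen, C4 link).

Assumption: the L-tartaric-acid-derived catalyst is taken to give the (2R)-chromene 7 and its enantiomer the (2S)-chromene 11; if the observed sense is the reverse, the two catalysts are exchanged between steps 4 and 7.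

**Route**

Step 1
Reactants: 1 daphnetin (7,8-dihydroxy-2H-chromen-2-one)
Product: 2 7,8-bis(benzyloxy)-2H-chromen-2-one
Conditions: BnBr (2.4 equiv), K2CO3, DMF, 60 °C
Reagents that add atoms: benzyl bromide, BrCc1ccccc1
Why: Williamson etherification of both catechol hydroxyls; no stereocentre is involved.

Step 2
Reactants: 2 7,8-bis(benzyloxy)-2H-chromen-2-one
Product: 4 7,8-bis(benzyloxy)-2-ethoxy-2H-chromene, via lactol 3 (not isolated)
Conditions: i-Bu2AlH, CH2Cl2, −78 °C; aq. KNaC4H4O6 wash; crude in EtOH, pyridinium p-toluenesulfonate (cat.), 4 Å MS, rt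
Reagents that add atoms: ethanol, CCO
Why: low-temperature half-reduction of the lactone stops at the lactol, which is turned into the mixed acetal by acid-catalysed acetalisation; the acetal centre is racemic and is erased in the later boronate addition.

Step 3
Reactants: 5 4-(benzyloxy)phenylboronic acid
Product: 6 diethyl [4-(benzyloxy)phenyl]boronate
Conditions: EtOH, 3 Å MS (Soxhlet), reflux; concentrated and kept under Ar as a stock solution in EtOAc
Reagents that add atoms: ethanol, CCO
Why: condensation (esterification) of the boronic acid with ethanol, driven by removal of water over sieves; one batch is divided between steps 4 and 7 and no stereocentre is involved.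

Step 4
Reactants: 4 7,8-bis(benzyloxy)-2-ethoxy-2H-chromene; 6 diethyl [4-(benzyloxy)phenyl]boronate
Product: 7 (2R)-7,8-bis(benzyloxy)-2-[4-(benzyloxy)phenyl]-2H-chromene
Conditions: 6 (1.5 equiv), L-tartaric acid N,N-dibenzyl monoamide (10 mol %), Yb(OTf)3 (5 mol %), EtOAc, −20 °C
Reagents that add atoms: none
Why: enantioselective Brønsted-acid/lanthanide-triflate-catalysed addition of an aryl boronate to a 2H-chromene acetal, in which the acetal ionises to the achiral benzopyrylium ion and the tartrate-bound boronate delivers the aryl group to one face of C2, setting the C2 centre of the upper unit.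

Step 5
Reactants: 7 (2R)-7,8-bis(benzyloxy)-2-[4-(benzyloxy)phenyl]-2H-chromene
Product: 9 (2S)-7,8-bis(benzyloxy)-2-[4-(benzyloxy)phenyl]chroman-3-one, via alkylborane 8 (not isolated)
Conditions: BH3·SMe2, THF, 0 °C to rt; then N-methylmorpholine N-oxide (excess), (n-Pr4N)RuO4 (5 mol %), 4 Å MS, CH2Cl2, rt
Reagents that add atoms: N-methylmorpholine N-oxide, C[N+]1([O-])CCOCC1
Why: Brown hydroboration places boron on C3 (away from the benzylic carbon, anti to the 2-aryl group) and one-pot amine-oxide/perruthenate oxidation (Ley–Griffith type) takes the C–B bond through the alcohol to the ketone; C2 is untouched and its label changes from R to S only because C3 gains priority.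

Step 6
Reactants: 9 (2S)-7,8-bis(benzyloxy)-2-[4-(benzyloxy)phenyl]chroman-3-one
Product: 10 (2S)-7,8-bis(benzyloxy)-2-[4-(benzyloxy)phenyl]-3-(trimethylsilyloxy)-2H-chromene
Conditions: LiN(SiMe3)2, Me3SiCl (internal quench), THF, −78 °C; pentane, filtration, used crude
Reagents that add atoms: chlorotrimethylsilane, C[Si](C)(C)Cl
Why: kinetic enolisation removes a proton from the less hindered benzylic C4H2 and not from the tertiary, oxygen-bearing C2–H, and O-silylation gives the C3=C4 silyl enol ether with C2 unchanged.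

Step 7
Reactants: 4 7,8-bis(benzyloxy)-2-ethoxy-2H-chromene; 6 diethyl [4-(benzyloxy)phenyl]boronate
Product: 11 (2S)-7,8-bis(benzyloxy)-2-[4-(benzyloxy)phenyl]-2H-chromene
Conditions: 6 (1.5 equiv), D-tartaric acid N,N-dibenzyl monoamide (10 mol %), Yb(OTf)3 (5 mol %), EtOAc, −20 °C
Reagents that add atoms: none
Why: the same enantioselective boronate addition to the benzopyrylium ion with the mirror-image catalyst sets the opposite C2 configuration needed for the lower unit.

Step 8
Reactants: 11 (2S)-7,8-bis(benzyloxy)-2-[4-(benzyloxy)phenyl]-2H-chromene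
Product: 13 (2R)-7,8-bis(benzyloxy)-2-[4-(benzyloxy)phenyl]chroman-3-one, via alkylborane 12 (not isolated)
Conditions: BH3·SMe2, THF, 0 °C to rt; then N-methylmorpholine N-oxide (excess), (n-Pr4N)RuO4 (5 mol %), 4 Å MS, CH2Cl2, rt
Reagents that add atoms: N-methylmorpholine N-oxide, C[N+]1([O-])CCOCC1
Why: Brown hydroboration at C3 followed by one-pot amine-oxide/perruthenate oxidation gives the flavan-3-one as in step 5, with C2 untouched.

Step 9
Reactants: 13 (2R)-7,8-bis(benzyloxy)-2-[4-(benzyloxy)phenyl]chroman-3-one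
Product: 15 tert-butyl (2R,3R)-7,8-bis(benzyloxy)-2-[4-(benzyloxy)phenyl]chroman-3-yl carbonate, via lithium alkoxide 14 (not isolated)
Conditions: LiBH(s-Bu)3, THF, −78 °C; then Boc2O, −78 to 0 °C
Reagents that add atoms: di-tert-butyl dicarbonate, CC(C)(C)OC(=O)OC(=O)OC(C)(C)C
Why: the bulky trialkylborohydride attacks the ketone from the face opposite the 2-aryl group (substrate-controlled hydride reduction, as in the catechin-to-epicatechin oxidation–reduction sequence), setting the 2,3-cis C3 centre, and the alkoxide is O-acylated in the same pot.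

Step 10
Reactants: 15 tert-butyl (2R,3R)-7,8-bis(benzyloxy)-2-[4-(benzyloxy)phenyl]chroman-3-yl carbonate
Product: 16 3,4-cyclic carbonate of (2R,3R,4R)-7,8-bis(benzyloxy)-2-[4-(benzyloxy)phenyl]chroman-3,4-diol (all-cis)
Conditions: DDQ (1.5 equiv), 2,6-di-tert-butylpyridine, 4 Å MS, CH2Cl2, 0 °C to rt
Reagents that add atoms: none
Why: Proposed new method: DDQ abstracts hydride from C4 (benzylic and para to the 7-benzyloxy group, the known site of DDQ functionalisation of flavan-3-ol ethers), and the carbonyl oxygen of the neighbouring cis-3-O-Boc group traps the cation in a 5-exo mode with loss of isobutene, so the new C4–O bond is necessarily cis to C3–O (the all-cis teracacidin arrangement); the closest known types are DDQ C4-alkoxylation of flavan-3-ols and Boc-carbonate participation in cation cyclisations.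

Step 11
Reactants: 10 (2S)-7,8-bis(benzyloxy)-2-[4-(benzyloxy)phenyl]-3-(trimethylsilyloxy)-2H-chromene; 16 all-cis cyclic carbonate
Product: 18 interflavan ketone (4-aryl-flavan-3-one linked C4→C6 to carbonate 16; C4 epimers), via enolonium 17 (not isolated)
Conditions: 10 added slowly to PhI(OH)OTs (1.0 equiv), BF3·OEt2 (1.5 equiv), CH2Cl2, −78 °C; then 16 (2.0 equiv, excess recovered), −78 to −30 °C
Reagents that add atoms: none
Why: umpolung α-arylation of a ketone through an enolonium species (Koser-type trivalent-iodine oxidation of the silyl enol ether), in which C4 of 17 becomes electrophilic and is attacked in a Friedel–Crafts sense by the most electron-rich free position of 16 (C6, ortho to the 7-benzyloxy group and para to the ring oxygen); C2 of both units is untouched and the new C4 centre is left as an epimer mixture because step 12 erases it.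

Step 12
Reactants: 18 interflavan ketone
Product: 20 4-aryl-flav-3-ene (upper C2 as in 7; lower unit as in 16), via enol triflate 19 (not isolated)
Conditions: KN(SiMe3)2, THF, −78 °C; PhNTf2, −78 to 0 °C; then Pd(OAc)2 (5 mol %), PPh3 (10 mol %), HCO2H, n-Bu3N, DMF, 50 °C
Reagents that add atoms: none
Why: both C4 epimers give the same doubly benzylic enolate, which is O-triflated and then reduced by palladium-catalysed formate hydride transfer (oxidative addition to zerovalent palladium, formate exchange, reductive elimination) to the trisubstituted C3=C4 alkene, leaving C2 intact.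

Step 13
Reactants: 20 4-aryl-flav-3-ene
Product: 23 hexa-O-benzyl derivative of the target, via organoborane 21 (not isolated), via carbonate alcohol 22 (not isolated)
Conditions: BH3·THF (excess), THF, 0 to 40 °C; then aq. NaOH, H2O2, 0 °C to rt
Reagents that add atoms: hydrogen peroxide, OO
Why: Brown hydroboration–oxidation adds H (to C4) and B (to the less substituted C3) syn from the face opposite the 2-aryl group and oxidation proceeds with retention, so C3–OH is trans to both aryl groups and the 4-aryl group is cis to the 2-aryl group (2,3-trans-3,4-trans, compare 1-arylcyclohexene giving trans-2-arylcyclohexanol); the hydroxide of the work-up then saponifies the cyclic carbonate.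

Step 14
Reactants: 23 hexa-O-benzyl derivative of the target
Product: 24 target
Conditions: H2 (1 atm), Pd(OH)2/C, THF/MeOH, rt, stopped at full debenzylation
Reagents that add atoms: none
Why: catalytic hydrogenolysis cleaves the six aryl benzyl ethers under neutral conditions much faster than the secondary benzylic C4–OH or the interflavan bond, and no stereocentre is touched.

**Compound list**

1 | daphnetin (7,8-dihydroxy-2H-chromen-2-one) | O=C1C=Cc2ccc(O)c(O)c2O1 | starting material
2 | 7,8-bis(benzyloxy)-2H-chromen-2-one | O=C1C=Cc2ccc(OCc3ccccc3)c(OCc3ccccc3)c2O1 | intermediate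
3 | 7,8-bis(benzyloxy)-2H-chromen-2-ol (lactol, racemic, not isolated) | OC1C=Cc2ccc(OCc3ccccc3)c(OCc3ccccc3)c2O1 | intermediate
4 | 7,8-bis(benzyloxy)-2-ethoxy-2H-chromene (racemic acetal) | CCOC1C=Cc2ccc(OCc3ccccc3)c(OCc3ccccc3)c2O1 | intermediate
5 | 4-(benzyloxy)phenylboronic acid | OB(O)c1ccc(OCc2ccccc2)cc1 | starting material
6 | diethyl [4-(benzyloxy)phenyl]boronate | CCOB(OCC)c1ccc(OCc2ccccc2)cc1 | intermediate
7 | (2R)-7,8-bis(benzyloxy)-2-[4-(benzyloxy)phenyl]-2H-chromene | C(c1ccccc1)Oc1ccc([C@@H]2Oc3c(ccc(OCc4ccccc4)c3OCc3ccccc3)C=C2)cc1 | intermediate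
8 | 2,3-trans-3-boranyl-flavan from 7, boron anti to the 2-aryl group (not isolated) | C(c1ccccc1)Oc1ccc([C@@H]2Oc3c(ccc(OCc4ccccc4)c3OCc3ccccc3)C[C@H]2B)cc1 | intermediate
9 | (2S)-7,8-bis(benzyloxy)-2-[4-(benzyloxy)phenyl]chroman-3-one | C(c1ccccc1)Oc1ccc([C@@H]2Oc3c(ccc(OCc4ccccc4)c3OCc3ccccc3)CC2=O)cc1 | intermediate
10 | (2S)-7,8-bis(benzyloxy)-2-[4-(benzyloxy)phenyl]-3-(trimethylsilyloxy)-2H-chromene | C(c1ccccc1)Oc1ccc([C@@H]2Oc3c(ccc(OCc4ccccc4)c3OCc3ccccc3)C=C2O[Si](C)(C)C)cc1 | intermediate
11 | (2S)-7,8-bis(benzyloxy)-2-[4-(benzyloxy)phenyl]-2H-chromene | C(c1ccccc1)Oc1ccc([C@H]2Oc3c(ccc(OCc4ccccc4)c3OCc3ccccc3)C=C2)cc1 | intermediate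
12 | 2,3-trans-3-boranyl-flavan from 11, boron anti to the 2-aryl group (not isolated) | C(c1ccccc1)Oc1ccc([C@H]2Oc3c(ccc(OCc4ccccc4)c3OCc3ccccc3)C[C@@H]2B)cc1 | intermediate
13 | (2R)-7,8-bis(benzyloxy)-2-[4-(benzyloxy)phenyl]chroman-3-one | C(c1ccccc1)Oc1ccc([C@H]2Oc3c(ccc(OCc4ccccc4)c3OCc3ccccc3)CC2=O)cc1 | intermediate
14 | lithium (2R,3R)-7,8-bis(benzyloxy)-2-[4-(benzyloxy)phenyl]chroman-3-olate, 2,3-cis (not isolated) | C(c1ccccc1)Oc1ccc([C@H]2Oc3c(ccc(OCc4ccccc4)c3OCc3ccccc3)C[C@H]2[O-])cc1.[Li+] | intermediate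
15 | tert-butyl (2R,3R)-7,8-bis(benzyloxy)-2-[4-(benzyloxy)phenyl]chroman-3-yl carbonate (2,3-cis) | C(c1ccccc1)Oc1ccc([C@H]2Oc3c(ccc(OCc4ccccc4)c3OCc3ccccc3)C[C@H]2OC(=O)OC(C)(C)C)cc1 | intermediate
16 | 3,4-cyclic carbonate of (2R,3R,4R)-7,8-bis(benzyloxy)-2-[4-(benzyloxy)phenyl]chroman-3,4-diol (all-cis; tri-O-benzyl-teracacidin carbonate) | C(c1ccccc1)Oc1ccc([C@H]2Oc3c(ccc(OCc4ccccc4)c3OCc3ccccc3)[C@H]3OC(=O)O[C@@H]23)cc1 | intermediate
17 | enolonium: (2S)-3-{[phenyl(tosyloxy)-λ3-iodanyl]oxy}-2H-chromene derived from 10 (not isolated) | C(c1ccccc1)Oc1ccc([C@@H]2Oc3c(ccc(OCc4ccccc4)c3OCc3ccccc3)C=C2OI(c2ccccc2)OS(=O)(=O)c2ccc(C)cc2)cc1 | intermediate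
18 | interflavan ketone: (2S)-7,8-bis(benzyloxy)-2-[4-(benzyloxy)phenyl]-3-oxochroman-4-yl bonded through C4 to C6 of carbonate 16 (C4 epimer mixture) | C(c1ccccc1)Oc1ccc([C@H]2Oc3c(cc(C4c5ccc(OCc6ccccc6)c(OCc6ccccc6)c5O[C@@H](c5ccc(OCc6ccccc6)cc5)C4=O)c(OCc4ccccc4)c3OCc3ccccc3)[C@H]3OC(=O)O[C@@H]23)cc1 | intermediate
19 | enol triflate of 18 (C3–OTf, C3=C4; not isolated) | C(c1ccccc1)Oc1ccc([C@H]2Oc3c(cc(C=4c5ccc(OCc6ccccc6)c(OCc6ccccc6)c5O[C@@H](c5ccc(OCc6ccccc6)cc5)C4OS(=O)(=O)C(F)(F)F)c(OCc4ccccc4)c3OCc3ccccc3)[C@H]3OC(=O)O[C@@H]23)cc1 | intermediate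
20 | 4-aryl-flav-3-ene: upper 2H-chromene (C2 spatial arrangement as in 7) bonded through C4 to C6 of carbonate 16 | C(c1ccccc1)Oc1ccc([C@H]2Oc3c(cc(C=4c5ccc(OCc6ccccc6)c(OCc6ccccc6)c5O[C@@H](c5ccc(OCc6ccccc6)cc5)C4)c(OCc4ccccc4)c3OCc3ccccc3)[C@H]3OC(=O)O[C@@H]23)cc1 | intermediate
21 | organoborane from 20: upper C3 boranyl anti to the 2-aryl group, H at C4 syn to boron (not isolated) | C(c1ccccc1)Oc1ccc([C@H]2Oc3c(cc([C@H]4c5ccc(OCc6ccccc6)c(OCc6ccccc6)c5O[C@@H](c5ccc(OCc6ccccc6)cc5)[C@@H]4B)c(OCc4ccccc4)c3OCc3ccccc3)[C@H]3OC(=O)O[C@@H]23)cc1 | intermediate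
22 | carbonate alcohol: upper unit 2,3-trans-3,4-trans flavan-3-ol (2S,3R, target arrangement), lower unit still the cyclic carbonate (not isolated) | C(c1ccccc1)Oc1ccc([C@H]2Oc3c(cc([C@H]4c5ccc(OCc6ccccc6)c(OCc6ccccc6)c5O[C@@H](c5ccc(OCc6ccccc6)cc5)[C@@H]4O)c(OCc4ccccc4)c3OCc3ccccc3)[C@H]3OC(=O)O[C@@H]23)cc1 | intermediate
23 | hexa-O-benzyl derivative of the target (all six phenols benzylated; upper 3-OH and lower 3,4-diol free; all stereocentres as in the target) | C(c1ccccc1)Oc1ccc([C@H]2Oc3c(cc([C@H]4c5ccc(OCc6ccccc6)c(OCc6ccccc6)c5O[C@@H](c5ccc(OCc6ccccc6)cc5)[C@@H]4O)c(OCc4ccccc4)c3OCc3ccccc3)[C@@H](O)[C@H]2O)cc1 | intermediate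
24 | (2R,3R,4R)-6-[(2S,3R,4S)-3,7,8-trihydroxy-2-(4-hydroxyphenyl)chroman-4-yl]-2-(4-hydroxyphenyl)chroman-3,4,7,8-tetrol | Oc1ccc([C@H]2Oc3c(cc([C@H]4c5ccc(O)c(O)c5O[C@@H](c5ccc(O)cc5)[C@@H]4O)c(O)c3O)[C@@H](O)[C@H]2O)cc1 | target

**Step count and risks**

Total steps: 14. Longest linear sequence: 10 (steps 1, 2, 7, 8, 9, 10, 11, 12, 13, 14).

Most likely to fail, first: step 11. The enolonium 17 can lose the C2 proton to give a 3-oxidoflavylium pigment, be captured by tosylate, or arylate a second molecule of product instead of 16. The fallback moves the reversed polarity to the other partner. It sets out from 16, which is treated with MesI(OH)OTs in CH2Cl2/CF3CH2OH to give the aryl(mesityl)iodonium tosylate F1 (iodine at C6, the same most nucleophilic position). F1 then arylates the unchanged silyl enol ether 10 under Cu(OTf)2 catalysis (10 mol %, CH2Cl2, rt), the less hindered flavan aryl group being transferred in preference to mesityl. This comes back to the route at 18.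

Second: step 10. The Boc-trapped DDQ oxidation is untested; hydride abstraction at C2, or loss of the C3 proton from the C4 cation, may compete. The fallback sets out from chromene 11. NBS in aqueous THF at 0 °C adds bromine to C3 anti to the 2-aryl group and water to the benzylic C4 anti to bromine, giving the trans-bromohydrin F2 (4-OH cis to the aryl group). Boc2O/DMAP converts it into the 4-O-Boc bromide F3. AgOTf in CH2Cl2 then removes bromide while the Boc carbonyl oxygen displaces it at C3 with inversion and loses isobutene. This gives the all-cis cyclic carbonate and comes back to the route at 16.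

Third: step 12. Zerovalent palladium with formate may also open the allylic aryl ether (C2–O1) of product 20 or the benzylic carbonate of the lower unit. The fallback sets out from ketone 18. After equilibration of C4 with Et3N to the 2,4-cis ketone, LiBH(s-Bu)3 at −78 °C delivers hydride opposite both aryl groups to give the all-cis alcohol F4. MsCl/Et3N gives the mesylate F5. DBU in toluene at 60 °C removes the doubly benzylic, anti-periplanar C4–H in an E2 elimination. This comes back to the route at alkene 20.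

**Further compounds**

F1 | step 11 | mesityl(aryl)iodonium tosylate of 16 with iodine on C6 of the lower unit | C(c1ccccc1)Oc1ccc([C@H]2Oc3c(cc([I+]c4c(C)cc(C)cc4C)c(OCc4ccccc4)c3OCc3ccccc3)[C@H]3OC(=O)O[C@@H]23)cc1.[O-]S(=O)(=O)c1ccc(C)cc1
F2 | step 10 | (2R,3S,4R)-7,8-bis(benzyloxy)-2-[4-(benzyloxy)phenyl]-3-bromochroman-4-ol (trans-bromohydrin) | C(c1ccccc1)Oc1ccc([C@H]2Oc3c(ccc(OCc4ccccc4)c3OCc3ccccc3)[C@@H](O)[C@@H]2Br)cc1
F3 | step 10 | tert-butyl carbonate of F2 (4-O-Boc, 3-bromo) | C(c1ccccc1)Oc1ccc([C@H]2Oc3c(ccc(OCc4ccccc4)c3OCc3ccccc3)[C@@H](OC(=O)OC(C)(C)C)[C@@H]2Br)cc1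
F4 | step 12 | all-cis alcohol from 18 (upper 2-aryl, 3-OH and 4-aryl all cis; lower unit as in 16) | C(c1ccccc1)Oc1ccc([C@H]2Oc3c(cc([C@H]4c5ccc(OCc6ccccc6)c(OCc6ccccc6)c5O[C@@H](c5ccc(OCc6ccccc6)cc5)[C@H]4O)c(OCc4ccccc4)c3OCc3ccccc3)[C@H]3OC(=O)O[C@@H]23)cc1
F5 | step 12 | methanesulfonate of F4 | C(c1ccccc1)Oc1ccc([C@H]2Oc3c(cc([C@H]4c5ccc(OCc6ccccc6)c(OCc6ccccc6)c5O[C@@H](c5ccc(OCc6ccccc6)cc5)[C@H]4OS(C)(=O)=O)c(OCc4ccccc4)c3OCc3ccccc3)[C@H]3OC(=O)O[C@@H]23)cc1
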